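**Plan**

1. Numbering: ring C1 (CHOAc beside the alkene), C2=C3, C4 (CHOBz), C5 (C–OH), C6 (CHOAc), C7 = CH2 on C5. Primed locants are sugar numbering of the precursors (C1'=C7, C2'=C5, C3'=C6, C4'=C1, C5'=C2, C6'=C3, C7'=C4).
2. Cuts: the O7 benzoate and the acetyl placement (ester level), then the ring bond C4–C5 in a retro-[3,3] step that ties O7 to C2, then C2–C3 (acetylide plus aldehyde).
3. Enabling feature: the ring holds a 4-pentenal unit C7(=O)–C5–C4–C3=C2 whose C5 also carries oxygen. Joining O7 to C2 gives a 2-acetoxy-3,4-dihydro-2H-pyran (ring O7, C7, C5, C6, C1, C2) carrying a (Z)-2-benzoyloxyvinyl group on C2, i.e. a 5-C-vinyl hydroxyglycal ester.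
4. Forward order: glucose-derived furanose, alkyne added at C5', pyranose, glycal (temporary pyran), Z-enol benzoate, then the [3,3] shift closes the cyclohexene (the only skeleton ring, formed last), then ester adjustment.
5. Stereochemistry: C6 and C1 are C3 and C4 of D-glucose. The propargylic centre C5' (L-ido) comes from chelation-controlled ethynylation and is consumed in the shift, which transfers it to quaternary C5. C4 follows from the Z-alkene geometry in the enforced boat.
6. Helpers: the pyran oxygen (becomes the C7 carbonyl O), 2-naphthylmethyl on O6 (removed in step 8), and the acetyl on the quaternary oxygen (relayed to O6 in step 8, so it ends in the target).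

Key step: step 7

Remark: diacetone-D-glucose, 2-(bromomethyl)naphthalene, ethynylmagnesium bromide and the ruthenium complex are taken as commercial; the allylic oxygen O3' is carried as an ether because an ester there would be expected to undergo a thermal allylic acyloxy shift under the conditions of step 7.

**Route**

Step 1
Reactants: 1 1,2:5,6-di-O-isopropylidene-α-D-glucofuranose
Product: 2 1,2:5,6-di-O-isopropylidene-3-O-(2-naphthylmethyl)-α-D-glucofuranose
Conditions: NaH, 2-(bromomethyl)naphthalene, DMF, 0 °C to rt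
Reagents that add atoms: 2-(bromomethyl)naphthalene, BrCc1ccc2ccccc2c1
Why: Williamson etherification of the only free hydroxyl; the naphthylmethyl ether is a non-acyl group for the later allylic position, can chelate magnesium in step 3 and is removable with DDQ beside esters and the alkene.

Step 2
Reactants: 2 1,2:5,6-di-O-isopropylidene-3-O-(2-naphthylmethyl)-α-D-glucofuranose
Product: 4 1,2-O-isopropylidene-3-O-(2-naphthylmethyl)-α-D-xylo-pentodialdo-1,4-furanose, via 5,6-diol 3 (not isolated)
Conditions: H5IO6 (1.3 equiv), EtOAc, rt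
Reagents that add atoms: none
Why: Periodic acid should hydrolyse the more labile terminal acetal and cleave the freed glycol in the same flask (Malaprade glycol cleavage), leaving the 1,2-acetal and the C2–C4 stereocentres untouched.

Step 3
Reactants: 4 1,2-O-isopropylidene-3-O-(2-naphthylmethyl)-α-D-xylo-pentodialdo-1,4-furanose
Product: 5 6,7-dideoxy-1,2-O-isopropylidene-3-O-(2-naphthylmethyl)-β-L-ido-hept-6-ynofuranose
Conditions: HC≡CMgBr, THF/Et2O, −78 °C to 0 °C; aq. work-up
Reagents that add atoms: ethynylmagnesium bromide, C#C[Mg]Br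
Why: Grignard addition under Cram-chelate control (Mg held between the aldehyde oxygen and the ring/ether oxygens) should favour the 5S (L-ido) carbinol, the centre that later fixes the face of the [3,3] shift; the D-gluco epimer would be removed by chromatography.

Step 4
Reactants: 5 6,7-dideoxy-1,2-O-isopropylidene-3-O-(2-naphthylmethyl)-β-L-ido-hept-6-ynofuranose
Product: 7 1,2,4-tri-O-acetyl-6,7-dideoxy-3-O-(2-naphthylmethyl)-L-ido-hept-6-ynopyranose, via free heptynose 6 (not isolated)
Conditions: Amberlite IR-120 (H+), dioxane/H2O, 80 °C; filter, evaporate; Ac2O, pyridine, DMAP (cat.), 0 °C to rt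
Reagents that add atoms: acetic anhydride, CC(=O)OC(C)=O
Why: Acid-catalysed acetal hydrolysis frees the reducing sugar, which should close through O5' to the pyranose (a 5-C-ethynyl xylopyranose whose chair keeps O2', O3' and O4' equatorial at the cost of one axial alkyne) and is trapped by peracetylation; no stereocentre other than the anomeric one is touched.

Step 5
Reactants: 7 1,2,4-tri-O-acetyl-6,7-dideoxy-3-O-(2-naphthylmethyl)-L-ido-hept-6-ynopyranose
Product: 9 2,4-di-O-acetyl-1,5-anhydro-6,7-dideoxy-3-O-(2-naphthylmethyl)-L-xylo-hept-1-en-6-ynitol, via glycosyl bromide 8 (not isolated)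
Conditions: HBr (33% in AcOH), CH2Cl2, 0 °C; evaporate with toluene; DBU, CH2Cl2, 0 °C to rt
Reagents that add atoms: none
Why: Anomeric acetate to axial bromide, then E2 loss of the trans-diaxial H2'/Br pair with DBU, the standard dehydrobromination route to 2-acyloxyglycals; it installs the enol ether half of the allyl vinyl ether.

Step 6
Reactants: 9 2,4-di-O-acetyl-1,5-anhydro-6,7-dideoxy-3-O-(2-naphthylmethyl)-L-xylo-hept-1-en-6-ynitol
Product: 10 (6Z)-2,4-di-O-acetyl-1,5-anhydro-7-O-benzoyl-6-deoxy-3-O-(2-naphthylmethyl)-L-xylo-hepta-1,6-dienitol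
Conditions: benzoic acid (1.2 equiv), [Ru(η3-2-methylallyl)2(dppb)] (3 mol%), toluene, 60 °C
Reagents that add atoms: benzoic acid, O=C(O)c1ccccc1
Why: Ruthenium-vinylidene-mediated anti-Markovnikov addition of a carboxylic acid to a terminal alkyne should give the (Z)-enol ester, placing the benzoate on C7' with the alkene geometry that later defines C4.

Step 7
Reactants: 10 (6Z)-2,4-di-O-acetyl-1,5-anhydro-7-O-benzoyl-6-deoxy-3-O-(2-naphthylmethyl)-L-xylo-hepta-1,6-dienitol
Product: 11 cyclohexene aldehyde (C5 bears CHO and OAc; C1 OAc; C4 OBz; C6 O-CH2-2-naphthyl; ring configuration as in 15)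
Conditions: o-dichlorobenzene (0.02 M, degassed), 2,6-di-tert-butylpyridine (0.1 equiv), sealed tube, 180–200 °C
Reagents that add atoms: none
Why: Thermal [3,3]-sigmatropic (Claisen) rearrangement of the allyl vinyl ether C2'=C1'–O5'–C5'–C6'=C7' held in the dihydropyran: C2'–C7' (target C5–C4) forms as O5'–C5' breaks, giving the C7 aldehyde and the C2=C3 alkene; the closest known reaction type is the thermal Claisen carbocyclisation of 5-C-vinyl glycals (2-alkenyl-3,4-dihydro-2H-pyrans) to cyclohex-3-enecarbaldehydes. The cyclohexene closes by C–C bond formation between the enol-ether carbon and the enol-ester terminus in a ring contraction of the pyran, and because the termini are tied by C3'–C4' the six-atom array must be a boat (bicyclo[2.2.2]-like), suprafacial on both components. Quaternary C5 is controlled by C5': the new bond reaches C2' on the face that carries the vinyl group, which puts the formyl carbon cis to O6 and the acetoxy group cis to O1 and O4. C4 is controlled by the Z geometry of the enol benzoate, whose inside substituent points toward the C3'–C4' bridge in the boat and so ends cis to the C5 oxygen. The step needs the sigmatropic path to win over allylic acyloxy shift and ionisation of the glycal, which the ether at allylic O3' and acid-free conditions should secure. The L-ido pattern helps, because the reactive half-chair with an axial vinyl group keeps O3' and O4' equatorial.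

Step 8
Reactants: 11 cyclohexene aldehyde (C5 CHO and OAc; C6 naphthylmethyl ether)
Product: 13 α-hydroxy aldehyde (C5 bears CHO and OH; C1 and C6 OAc; C4 OBz; ring configuration as in 15), via hydroxy acetate 12 (not isolated)
Conditions: DDQ (1.5 equiv), CH2Cl2/pH 7 buffer (10:1), 0 °C to rt; aq. NaHCO3 wash; DBU (0.2 equiv), CH2Cl2, 0 °C; AcOH quench
Reagents that add atoms: none
Why: Oxidative cleavage of the naphthylmethyl ether frees O6, and base-catalysed O-to-O acyl migration through a five-membered orthoacid should then move the tertiary acetate to the neighbouring secondary hydroxyl, driven by relief of the tertiary ester and with no other free hydroxyl to receive an acyl group; no stereocentre is touched.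

Step 9
Reactants: 13 α-hydroxy aldehyde (C5 CHO and OH; C1 and C6 OAc; C4 OBz)
Product: 14 diol (C5 bears CH2OH and OH; C1 and C6 OAc; C4 OBz; ring configuration as in 15)
Conditions: NaBH(OAc)3, AcOH, CH2Cl2, 0 °C to rt
Reagents that add atoms: none
Why: Acetoxyborohydride reduction of the aldehyde, assisted by ligand exchange with the α-hydroxyl, under weakly acidic conditions that should prevent acyl migration to the new primary alcohol; esters and the alkene are inert.

Step 10
Reactants: 14 diol (C5 CH2OH and OH; C1 and C6 OAc; C4 OBz)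
Product: 15 [(1S,2S,5R,6S)-5,6-bis(acetyloxy)-2-(benzoyloxy)-1-hydroxycyclohex-3-en-1-yl]methyl benzoate
Conditions: BzCl (1.1 equiv), pyridine, CH2Cl2, −20 °C to 0 °C
Reagents that add atoms: benzoyl chloride, O=C(Cl)c1ccccc1
Why: Pyridine-mediated acylation should take the primary hydroxyl only, since the tertiary carbinol is inert under these conditions, and the cold, short reaction leaves no time for acyl migration.

**Compound list**

1 | 1,2:5,6-di-O-isopropylidene-α-D-glucofuranose | CC1(C)OC[C@@H](O1)[C@H]1O[C@@H]2OC(C)(C)O[C@@H]2[C@H]1O | starting material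
2 | 1,2:5,6-di-O-isopropylidene-3-O-(2-naphthylmethyl)-α-D-glucofuranose | CC1(C)OC[C@@H](O1)[C@H]1O[C@@H]2OC(C)(C)O[C@@H]2[C@H]1OCc1ccc2ccccc2c1 | intermediate
3 | 1,2-O-isopropylidene-3-O-(2-naphthylmethyl)-α-D-glucofuranose (5,6-diol) | OC[C@@H](O)[C@H]1O[C@@H]2OC(C)(C)O[C@@H]2[C@H]1OCc1ccc2ccccc2c1 | intermediate
4 | 1,2-O-isopropylidene-3-O-(2-naphthylmethyl)-α-D-xylo-pentodialdo-1,4-furanose | O=C[C@H]1O[C@@H]2OC(C)(C)O[C@@H]2[C@H]1OCc1ccc2ccccc2c1 | intermediate
5 | 6,7-dideoxy-1,2-O-isopropylidene-3-O-(2-naphthylmethyl)-β-L-ido-hept-6-ynofuranose | C#C[C@H](O)[C@H]1O[C@@H]2OC(C)(C)O[C@@H]2[C@H]1OCc1ccc2ccccc2c1 | intermediate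
6 | 6,7-dideoxy-3-O-(2-naphthylmethyl)-L-ido-hept-6-ynopyranose (anomer mixture) | OC1[C@H](O)[C@@H](OCc2ccc3ccccc3c2)[C@H](O)[C@H](C#C)O1 | intermediate
7 | 1,2,4-tri-O-acetyl-6,7-dideoxy-3-O-(2-naphthylmethyl)-L-ido-hept-6-ynopyranose (anomer mixture) | CC(=O)OC1[C@H](OC(C)=O)[C@@H](OCc2ccc3ccccc3c2)[C@H](OC(C)=O)[C@H](C#C)O1 | intermediate
8 | 2,4-di-O-acetyl-6,7-dideoxy-3-O-(2-naphthylmethyl)-L-ido-hept-6-ynopyranosyl bromide | BrC1[C@H](OC(C)=O)[C@@H](OCc2ccc3ccccc3c2)[C@H](OC(C)=O)[C@H](C#C)O1 | intermediate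
9 | 2,4-di-O-acetyl-1,5-anhydro-6,7-dideoxy-3-O-(2-naphthylmethyl)-L-xylo-hept-1-en-6-ynitol | O1C=C(OC(C)=O)[C@@H](OCc2ccc3ccccc3c2)[C@H](OC(C)=O)[C@@H]1C#C | intermediate
10 | (6Z)-2,4-di-O-acetyl-1,5-anhydro-7-O-benzoyl-6-deoxy-3-O-(2-naphthylmethyl)-L-xylo-hepta-1,6-dienitol | O1C=C(OC(C)=O)[C@@H](OCc2ccc3ccccc3c2)[C@H](OC(C)=O)[C@@H]1/C=C\OC(=O)c1ccccc1 | intermediate
11 | cyclohexene aldehyde: C5 bears CHO and OAc, C1 OAc, C4 OBz, C6 2-naphthylmethyl ether | CC(=O)O[C@@H]1C=C[C@H](OC(=O)c2ccccc2)[C@@](OC(C)=O)(C=O)[C@H]1OCc1ccc2ccccc2c1 | intermediate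
12 | hydroxy acetate: as 11 with free C6 hydroxyl | CC(=O)O[C@@H]1C=C[C@H](OC(=O)c2ccccc2)[C@@](OC(C)=O)(C=O)[C@H]1O | intermediate
13 | α-hydroxy aldehyde: C5 bears CHO and OH, C1 and C6 OAc, C4 OBz | CC(=O)O[C@@H]1C=C[C@H](OC(=O)c2ccccc2)[C@@](O)(C=O)[C@H]1OC(C)=O | intermediate
14 | diol: C5 bears CH2OH and OH, C1 and C6 OAc, C4 OBz | CC(=O)O[C@@H]1C=C[C@H](OC(=O)c2ccccc2)[C@@](O)(CO)[C@H]1OC(C)=O | intermediate
15 | [(1S,2S,5R,6S)-5,6-bis(acetyloxy)-2-(benzoyloxy)-1-hydroxycyclohex-3-en-1-yl]methyl benzoate | CC(=O)O[C@@H]1C=C[C@H](OC(=O)c2ccccc2)[C@@](O)(COC(=O)c2ccccc2)[C@H]1OC(C)=O | target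

**Count**

Total steps: 10. Longest linear sequence: 10 (fully linear from 1).

**Steps most likely to fail**

Step 7. The boat transition state may not be reached before thermal side processes take over. These are Z-to-E isomerisation of the enol benzoate, which would give the C4 epimer, and ionisation or elimination of the glycal. The fallback replaces the thermal shift by the low-temperature ester-enolate (Ireland–Claisen) ring contraction; it sets out from 7 and comes back at 11. Compound 7 would be deacetylated at the anomeric position (hydrazine acetate, DMF) to the hemiacetal F1. Oxidation with Dess–Martin periodinane should give the δ-lactone F2, and the ruthenium-catalysed benzoic acid addition of step 6 the (Z)-enol benzoate lactone F3. Soft enolisation (TBSOTf, Et3N, toluene, −78 °C to 80 °C) should give the cyclic ketene silyl acetal F4, which rearranges through the same boat to the silyl ester F5. Aqueous work-up gives the acid F6, which is converted into the S-ethyl thioester F7 (EtSH, EDC, DMAP) and reduced (Et3SiH, Pd/C, Fukuyama reduction) to aldehyde 11.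

Step 8. The trans-1,2 acetyl shift from the tertiary to the secondary oxygen may be slow, so that base-induced α-ketol rearrangement of the aldehyde or migration of a benzoate competes. The fallback avoids this shift; it sets out from 12 and comes back at 14. The free hydroxyl of 12 would be acetylated (Ac2O, pyridine) to the triacetate aldehyde F8. Reduction (NaBH4, MeOH, −20 °C) gives the primary alcohol F9. On treatment with Et3N the tertiary acetate should move to the adjacent primary hydroxyl, the sterically easy direction, giving the primary acetate F10. Selective methanolysis of the primary acetate (Candida antarctica lipase B, MeOH/MTBE) should then give diol 14.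

Step 3. Facial selectivity in the ethynyl addition may be poor, giving much of the D-gluco epimer. The fallback moves stereocontrol to a reagent-controlled reduction; it sets out from 4 and comes back at 5. Aldehyde 4 would be treated with lithium (trimethylsilyl)acetylide to give the epimeric carbinols F11 and oxidised (Dess–Martin periodinane) to the ynone F12. Noyori transfer hydrogenation (Ru–TsDPEN, iPrOH, with the catalyst enantiomer chosen to deliver the 5S alcohol) should give the silylated L-ido carbinol F13. Desilylation (K2CO3, MeOH) gives 5.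

Further compounds

F1 | step 7 | 2,4-di-O-acetyl-6,7-dideoxy-3-O-(2-naphthylmethyl)-L-ido-hept-6-ynopyranose (hemiacetal) | OC1[C@H](OC(C)=O)[C@@H](OCc2ccc3ccccc3c2)[C@H](OC(C)=O)[C@H](C#C)O1
F2 | step 7 | 2,4-di-O-acetyl-6,7-dideoxy-3-O-(2-naphthylmethyl)-L-ido-hept-6-ynono-1,5-lactone | O=C1[C@H](OC(C)=O)[C@@H](OCc2ccc3ccccc3c2)[C@H](OC(C)=O)[C@H](C#C)O1
F3 | step 7 | (6Z)-2,4-di-O-acetyl-7-O-benzoyl-6-deoxy-3-O-(2-naphthylmethyl)-L-ido-hept-6-enono-1,5-lactone | O=C1[C@H](OC(C)=O)[C@@H](OCc2ccc3ccccc3c2)[C@H](OC(C)=O)[C@H](/C=C\OC(=O)c2ccccc2)O1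
F4 | step 7 | cyclic ketene tert-butyldimethylsilyl acetal of F3 | CC(C)(C)[Si](C)(C)OC1=C(OC(C)=O)[C@@H](OCc2ccc3ccccc3c2)[C@H](OC(C)=O)[C@H](/C=C\OC(=O)c2ccccc2)O1
F5 | step 7 | tert-butyldimethylsilyl ester of the C7 acid (ring as in 11) | CC(=O)O[C@@H]1C=C[C@H](OC(=O)c2ccccc2)[C@@](OC(C)=O)(C(=O)O[Si](C)(C)C(C)(C)C)[C@H]1OCc1ccc2ccccc2c1
F6 | step 7 | C7 carboxylic acid (ring as in 11) | CC(=O)O[C@@H]1C=C[C@H](OC(=O)c2ccccc2)[C@@](OC(C)=O)(C(=O)O)[C@H]1OCc1ccc2ccccc2c1
F7 | step 7 | S-ethyl thioester of F6 | CC(=O)O[C@@H]1C=C[C@H](OC(=O)c2ccccc2)[C@@](OC(C)=O)(C(=O)SCC)[C@H]1OCc1ccc2ccccc2c1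
F8 | step 8 | triacetate aldehyde: C5 bears CHO and OAc, C1 and C6 OAc, C4 OBz | CC(=O)O[C@@H]1C=C[C@H](OC(=O)c2ccccc2)[C@@](OC(C)=O)(C=O)[C@H]1OC(C)=O
F9 | step 8 | primary alcohol with tertiary acetate: C5 bears CH2OH and OAc | CC(=O)O[C@@H]1C=C[C@H](OC(=O)c2ccccc2)[C@@](OC(C)=O)(CO)[C@H]1OC(C)=O
F10 | step 8 | primary acetate with free tertiary hydroxyl: C5 bears CH2OAc and OH | CC(=O)O[C@@H]1C=C[C@H](OC(=O)c2ccccc2)[C@@](O)(COC(C)=O)[C@H]1OC(C)=O
F11 | step 3 | 6,7-dideoxy-1,2-O-isopropylidene-3-O-(2-naphthylmethyl)-7-C-trimethylsilyl-hept-6-ynofuranose (C5 epimers) | C[Si](C)(C)C#CC(O)[C@H]1O[C@@H]2OC(C)(C)O[C@@H]2[C@H]1OCc1ccc2ccccc2c1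
F12 | step 3 | corresponding 5-ulose (trimethylsilyl ynone) | C[Si](C)(C)C#CC(=O)[C@H]1O[C@@H]2OC(C)(C)O[C@@H]2[C@H]1OCc1ccc2ccccc2c1
F13 | step 3 | 7-C-trimethylsilyl derivative of 5 (β-L-ido, 5S) | C[Si](C)(C)C#C[C@H](O)[C@H]1O[C@@H]2OC(C)(C)O[C@@H]2[C@H]1OCc1ccc2ccccc2c1
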